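**Assumptions.** Numbering runs C1 (ethyl CH3) to C15 (propenyl CH3); C6′ and C8′ are the two CH2OH carbons. (R)-Ethyl 4-chloro-3-hydroxybutanoate, (R)-Roche ester, S-(2-pyridyl) propanethioate and PMBOCH2Cl are treated as purchasable reagents.

## Retrosynthetic overview
1. Target ⇐ global deprotection (HF·py, DDQ, ketal cleavage) ⇐ epoxy alcohol ⇐ hydroxyl-directed peracid epoxidation of a (Z)-trisubstituted allylic alcohol. This is the only ring formed, and it is made last-but-four.
2. That β-hydroxy ketone ⇐ photoredox/Cr Reformatsky-type aldol (key step, C8–C9 bond, sets C8 and C9) between α-bromo ketone **10** (C1–C8′) and (Z)-enal **19** (C9–C15).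
3. **10** ⇐ (R)-4-chloro-3-hydroxybutanoate (C5) via Ni/photoredox propionylation, ketalisation, Fráter–Seebach hydroxymethylation (C6), then vinyl ketone, oxa-Michael and α-bromination.
4. **19** ⇐ (R)-Roche ester (C12) via Z-Wittig (C13=C14) and Still–Gennari homologation to the Z-enal (C10=C11).

## Route

**Step 1**
Reactants: 1, ethyl (3R)-4-chloro-3-hydroxybutanoate
Product: 2, ethyl (3R)-3-hydroxy-4-iodobutanoate
Conditions: NaI, acetone, reflux
Reagents that add atoms: sodium iodide, [Na+].[I-]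
Why: Finkelstein SN2 at the primary carbon, so the carbinol stereocentre (C5) is untouched.

**Step 2**
Reactants: 2
Product: 3, ethyl (3S)-3-hydroxy-5-oxoheptanoate
Conditions: NiBr2·diglyme/dtbbpy (10 mol%), 4CzIPN (2 mol%), Hantzsch ester, DMA, blue LEDs, 25 °C
Reagents that add atoms: S-(2-pyridyl) propanethioate, CCC(=O)Sc1ccccn1
Why: Ni/photoredox reductive cross-electrophile acylation of the primary alkyl iodide forms the C3–C4 bond (ethyl ketone) under neutral conditions and leaves the C5 stereocentre alone.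

**Step 3**
Reactants: 3
Product: 4, ethyl (3S)-4-(2-ethyl-1,3-dioxolan-2-yl)-3-hydroxybutanoate
Conditions: (TMSOCH2)2, cat. TMSOTf, CH2Cl2, −78→0 °C; then PPTS, MeOH
Reagents that add atoms: 1,2-bis(trimethylsilyloxy)ethane, C[Si](C)(C)OCCO[Si](C)(C)C
Why: Noyori ketalisation masks the C3 ketone so it survives the enolate chemistry that follows.

**Step 4**
Reactants: 4
Product: 5, ethyl (2S,3S)-4-(2-ethyl-1,3-dioxolan-2-yl)-3-hydroxy-2-{[(4-methoxyphenyl)methoxy]methyl}butanoate (target C5 S, C6 S)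
Conditions: LDA (2.2 equiv), THF, −78→−20 °C; then PMBOCH2Cl, DMPU, −78→0 °C
Reagents that add atoms: 4-methoxybenzyl chloromethyl ether, COc1ccc(COCCl)cc1
Why: Fráter–Seebach alkylation of the chelated β-alkoxide/ester dianion; the electrophile attacks anti to the C5 substituent, so C6 (anti, 5S,6S) is set from the bought C5 centre.

**Step 5**
Reactants: 5
Product: 6, C5 tert-butyldimethylsilyl ether of 5
Conditions: TBSOTf, 2,6-lutidine, CH2Cl2, −78 °C
Reagents that add atoms: TBSOTf, CC(C)(C)[Si](C)(C)OS(=O)(=O)C(F)(F)F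
Why: silylation of the hindered secondary alcohol, with no stereochemical consequence.

**Step 6**
Reactants: 6
Product: 7, Weinreb amide (N-methoxy-N-methylamide) of the C7 acid
Conditions: MeNH(OMe)·HCl, iPrMgCl, THF, −20 °C
Reagents that add atoms: N,O-dimethylhydroxylamine hydrochloride, CONC.Cl
Why: Weinreb amidation gives a single-addition acyl donor while the α-stereocentre C6 is kept.

**Step 7**
Reactants: 7
Product: 8, (4S,5S)-5-[(TBS)oxy]-6-(2-ethyl-1,3-dioxolan-2-yl)-4-{[(4-methoxyphenyl)methoxy]methyl}hex-1-en-3-one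
Conditions: CH2=CHMgBr (3 equiv), THF, −78→0 °C
Reagents that add atoms: vinylmagnesium bromide, C=C[Mg]Br
Why: Weinreb–Nahm ketone synthesis gives the vinyl ketone without over-addition; C8 and C8′ are the vinyl carbons.

**Step 8**
Reactants: 8
Product: 9, (4S,5S)-5-[(TBS)oxy]-6-(2-ethyl-1,3-dioxolan-2-yl)-1-[(PMB)oxy]-4-{[(PMB)oxy]methyl}hexan-3-one
Conditions: PMBOH (5 equiv), PBu3 (10 mol%), THF, 0 °C→rt
Reagents that add atoms: 4-methoxybenzyl alcohol, COc1ccc(CO)cc1
Why: nucleophile-catalysed (phosphine) oxa-Michael addition under neutral conditions installs C8′–OPMB while avoiding β-elimination of the C5 silyl ether.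

**Step 9**
Reactants: 9
Product: 10, (4S,5S)-2-bromo analogue of 9 (C2 = C8, unresolved)
Conditions: LiHMDS, TMSCl, THF, −78 °C; then NBS, −78 °C
Reagents that add atoms: N-bromosuccinimide, O=C1CCC(=O)N1Br
Why: kinetic silyl enol ether forms at the unhindered CH2 (C8), and electrophilic bromination gives the α-bromo ketone. The C8 configuration is irrelevant because Step 18 passes through an enolate.

**Step 10**
Reactants: 11, methyl (2R)-3-hydroxy-2-methylpropanoate ((R)-Roche ester)
Product: 12, methyl (2R)-3-[(TBS)oxy]-2-methylpropanoate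
Conditions: TBSCl, imidazole, DMF, 0 °C→rt
Reagents that add atoms: TBSCl, CC(C)(C)[Si](C)(C)Cl
Why: silyl protection that carries the C12 stereocentre forward.

**Step 11**
Reactants: 12
Product: 13, (2R)-3-[(TBS)oxy]-2-methylpropanal
Conditions: DIBAL-H (1.1 equiv), CH2Cl2, −78 °C
Reagents that add atoms: none
Why: partial ester reduction at −78 °C stops at the aldehyde, which becomes C13.

**Step 12**
Reactants: 13
Product: 14, tert-butyldimethyl{[(2S,3Z)-2-methylhex-3-en-1-yl]oxy}silane
Conditions: EtPPh3Br, NaHMDS, THF, −78→0 °C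
Reagents that add atoms: ethyltriphenylphosphonium bromide, CC[P+](c1ccccc1)(c1ccccc1)c1ccccc1.[Br-]
Why: Z-selective Wittig olefination with a non-stabilised ylide sets C13=C14 (Z); C12 is unchanged.

**Step 13**
Reactants: 14
Product: 15, (2S,3Z)-2-methylhex-3-en-1-ol
Conditions: TBAF, THF, 0 °C
Reagents that add atoms: none
Why: fluoride desilylation to the free primary alcohol that will become C11.

**Step 14**
Reactants: 15
Product: 16, (2S,3Z)-2-methylhex-3-enal
Conditions: Dess–Martin periodinane, NaHCO3, CH2Cl2, 0 °C (use crude at once)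
Reagents that add atoms: none
Why: buffered DMP oxidation, mild enough to limit epimerisation of the allylic α-stereocentre.

**Step 15**
Reactants: 16
Product: 17, methyl (2Z,4S,5Z)-2,4-dimethylhepta-2,5-dienoate
Conditions: (CF3CH2O)2P(O)CH(CH3)CO2Me, KHMDS, 18-crown-6, THF, −78 °C
Reagents that add atoms: methyl 2-[bis(2,2,2-trifluoroethoxy)phosphoryl]propanoate, COC(=O)C(C)P(=O)(OCC(F)(F)F)OCC(F)(F)F
Why: Still–Gennari HWE gives the (Z)-trisubstituted enoate, so C9 is cis to C12 on C10=C11, which is the geometry needed for the target epoxide.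

**Step 16**
Reactants: 17
Product: 18, (2Z,4S,5Z)-2,4-dimethylhepta-2,5-dien-1-ol
Conditions: DIBAL-H (2.5 equiv), CH2Cl2, −78 °C
Reagents that add atoms: none
Why: 1,2-reduction of the ester to the allylic alcohol with no change in alkene geometry.

**Step 17**
Reactants: 18
Product: 19, (2Z,4S,5Z)-2,4-dimethylhepta-2,5-dienal
Conditions: MnO2 (20 equiv), CH2Cl2, 0 °C
Reagents that add atoms: none
Why: chemoselective allylic oxidation that gives the enal C9 electrophile.

**Step 18**
Reactants: 10 and 19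
Product: 20, aldol adduct (target numbering 5S,6S,8R,9S,12S; 10Z,13Z) with C7 ketone, C9 allylic alcohol, C3 ethylene ketal, C5-OTBS and C6′/C8′-OPMB
Conditions: CrCl2 (20 mol%), [Ir(dF(CF3)ppy)2(dtbbpy)]PF6 (1 mol%), Hantzsch ester (1.5 equiv), LiCl, THF, 455 nm LEDs, 25 °C
Reagents that add atoms: none
Why: Proposed new method: the excited Ir photocatalyst and Hantzsch ester reduce Cr(III) to Cr(II), which abstracts Br from **10** to give an O-bound Cr(III) (E)-enolate that adds to **19** through a Zimmerman–Traxler chair (anti aldol), with the α′-stereocentre C6 (bearing C6′H2OPMB and C5-OTBS) biasing the enolate face (Paterson-type 1,4-induction), so C8 and C9 are set together; the closest known reactions are CrCl2-mediated Reformatsky-type aldol and photoredox/Cr Nozaki–Hiyama–Kishi-type aldehyde additions.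

**Step 19**
Reactants: 20
Product: 21, epoxy alcohol (target numbering 5S,6S,8R,9S,10R,11S,12S; 13Z), ketal and OTBS/OPMB groups intact
Conditions: mCPBA (1.05 equiv), NaHCO3, CH2Cl2, −20→0 °C
Reagents that add atoms: mCPBA, OOC(=O)c1cccc(Cl)c1
Why: Henbest-type hydroxyl-directed epoxidation; A(1,3) strain in the (Z)-2-methyl allylic alcohol holds C9–H in the alkene plane, so the peracid is delivered syn to OH (threo). This gives the 10R,11S cis-epoxide stereospecifically from the Z-alkene, and the disubstituted C13=C14 alkene is much less reactive.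

**Step 20**
Reactants: 21
Product: 22, C9-O-TBS ether of 21
Conditions: TBSOTf, 2,6-lutidine, CH2Cl2, −78 °C
Reagents that add atoms: TBSOTf, CC(C)(C)[Si](C)(C)OS(=O)(=O)C(F)(F)F
Why: protecting C9–OH prevents PMP-acetal formation with C8′–OPMB in Step 22.

**Step 21**
Reactants: 22
Product: 23, C3 ethyl ketone (ketal removed) with both PMB ethers and both TBS ethers intact
Conditions: TESOTf, 2,4,6-collidine, CH2Cl2, 0 °C; then H2O
Reagents that add atoms: water, O
Why: Fujioka mild ketal cleavage through a collidinium intermediate avoids protic acid and so spares the epoxide.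

**Step 22**
Reactants: 23
Product: 24, C6′,C8′-diol (both PMB ethers removed; TBS at C5 and C9)
Conditions: DDQ (3 equiv), CH2Cl2/pH 7 buffer (18:1), 0 °C
Reagents that add atoms: none
Why: oxidative PMB cleavage under neutral conditions; the remaining hydroxyls are silylated, so no PMP acetals form.

**Step 23**
Reactants: 24
Product: 25, myriaporone 4
Conditions: HF·pyridine, pyridine, THF, 0→23 °C
Reagents that add atoms: none
Why: buffered fluoride removes both TBS ethers and leaves the epoxide, the alkenes and the stereocentres unchanged.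

Stereocentre check: C5 comes from 1; C6 is set in Step 4; C12 comes from 11; C8 and C9 are set in Step 18; C10 and C11 are set in Step 19. None is altered afterwards.

## Compound list
1 | ethyl (3R)-4-chloro-3-hydroxybutanoate | CCOC(=O)C[C@@H](O)CCl | starting material
2 | ethyl (3R)-3-hydroxy-4-iodobutanoate | CCOC(=O)C[C@@H](O)CI | intermediate
3 | ethyl (3S)-3-hydroxy-5-oxoheptanoate | CCOC(=O)C[C@@H](O)CC(=O)CC | intermediate
4 | ethyl (3S)-4-(2-ethyl-1,3-dioxolan-2-yl)-3-hydroxybutanoate | CCOC(=O)C[C@@H](O)CC1(CC)OCCO1 | intermediate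
5 | Fráter–Seebach product (2S,3S) | CCOC(=O)[C@@H](COCc1ccc(OC)cc1)[C@@H](O)CC1(CC)OCCO1 | intermediate
6 | C5 TBS ether of 5 | CCOC(=O)[C@@H](COCc1ccc(OC)cc1)[C@@H](O[Si](C)(C)C(C)(C)C)CC1(CC)OCCO1 | intermediate
7 | Weinreb amide | CON(C)C(=O)[C@@H](COCc1ccc(OC)cc1)[C@@H](O[Si](C)(C)C(C)(C)C)CC1(CC)OCCO1 | intermediate
8 | vinyl ketone | C=CC(=O)[C@@H](COCc1ccc(OC)cc1)[C@@H](O[Si](C)(C)C(C)(C)C)CC1(CC)OCCO1 | intermediate
9 | β-PMBO ketone | COc1ccc(COCCC(=O)[C@@H](COCc2ccc(OC)cc2)[C@@H](O[Si](C)(C)C(C)(C)C)CC2(CC)OCCO2)cc1 | intermediate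
10 | α-bromo ketone (C8 unresolved) | COc1ccc(COCC(Br)C(=O)[C@@H](COCc2ccc(OC)cc2)[C@@H](O[Si](C)(C)C(C)(C)C)CC2(CC)OCCO2)cc1 | intermediate
11 | methyl (2R)-3-hydroxy-2-methylpropanoate | COC(=O)[C@H](C)CO | starting material
12 | methyl (2R)-3-[(TBS)oxy]-2-methylpropanoate | COC(=O)[C@H](C)CO[Si](C)(C)C(C)(C)C | intermediate
13 | (2R)-3-[(TBS)oxy]-2-methylpropanal | O=C[C@H](C)CO[Si](C)(C)C(C)(C)C | intermediate
14 | (2S,3Z)-2-methylhex-3-enyl TBS ether | C/C=C\[C@H](C)CO[Si](C)(C)C(C)(C)C | intermediate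
15 | (2S,3Z)-2-methylhex-3-en-1-ol | C/C=C\[C@H](C)CO | intermediate
16 | (2S,3Z)-2-methylhex-3-enal | C/C=C\[C@H](C)C=O | intermediate
17 | methyl (2Z,4S,5Z)-2,4-dimethylhepta-2,5-dienoate | C/C=C\[C@H](C)/C=C(/C)C(=O)OC | intermediate
18 | (2Z,4S,5Z)-2,4-dimethylhepta-2,5-dien-1-ol | C/C=C\[C@H](C)/C=C(/C)CO | intermediate
19 | (2Z,4S,5Z)-2,4-dimethylhepta-2,5-dienal | C/C=C\[C@H](C)/C=C(/C)C=O | intermediate
20 | aldol adduct | C/C=C\[C@H](C)/C=C(/C)[C@@H](O)[C@@H](COCc1ccc(OC)cc1)C(=O)[C@@H](COCc1ccc(OC)cc1)[C@@H](O[Si](C)(C)C(C)(C)C)CC1(CC)OCCO1 | intermediate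
21 | epoxy alcohol | C/C=C\[C@H](C)[C@@H]1O[C@]1(C)[C@@H](O)[C@@H](COCc2ccc(OC)cc2)C(=O)[C@@H](COCc2ccc(OC)cc2)[C@@H](O[Si](C)(C)C(C)(C)C)CC2(CC)OCCO2 | intermediate
22 | C9-OTBS epoxide | C/C=C\[C@H](C)[C@@H]1O[C@]1(C)[C@@H](O[Si](C)(C)C(C)(C)C)[C@@H](COCc2ccc(OC)cc2)C(=O)[C@@H](COCc2ccc(OC)cc2)[C@@H](O[Si](C)(C)C(C)(C)C)CC2(CC)OCCO2 | intermediate
23 | ketal-free ketone | C/C=C\[C@H](C)[C@@H]1O[C@]1(C)[C@@H](O[Si](C)(C)C(C)(C)C)[C@@H](COCc2ccc(OC)cc2)C(=O)[C@@H](COCc2ccc(OC)cc2)[C@@H](O[Si](C)(C)C(C)(C)C)CC(=O)CC | intermediate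
24 | diol, bis-TBS | C/C=C\[C@H](C)[C@@H]1O[C@]1(C)[C@@H](O[Si](C)(C)C(C)(C)C)[C@@H](CO)C(=O)[C@@H](CO)[C@@H](O[Si](C)(C)C(C)(C)C)CC(=O)CC | intermediate
25 | myriaporone 4 | C/C=C\[C@H](C)[C@@H]1O[C@]1(C)[C@@H](O)[C@@H](CO)C(=O)[C@@H](CO)[C@@H](O)CC(=O)CC | target

**Total steps:** 23. **Longest linear sequence:** 15 (Steps 1–9, then 18–23).

## Three steps most likely to fail
1. **Step 18 (proposed new Cr/photoredox aldol).** Risks are poor C8/C9 diastereoselectivity and β-elimination of the C8′ PMB ether from the enolate. Fallback: use ketone **9** itself, form the (E)-dicyclohexylboron enolate (Cy2BCl, Me2NEt) and add enal **19** (Paterson anti-aldol, known chemistry).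
2. **Step 19 (epoxide diastereoselectivity).**
3. **Step 2 (Ni/photoredox acylation of a free iodohydrin, which risks epoxide formation).** Fallback: close the chlorohydrin to ethyl (R)-3,4-epoxybutanoate, open it with 2-lithio-2-ethyl-1,3-dithiane/BF3, and carry the dithiane as the C3 ketone surrogate, with oxidative unmasking after Step 17 in place of the ketal removal (Corey–Seebach, known chemistry).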